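**Plan**

- Retrosynthesis: the C12 acetate goes on last. The exocyclic C7=C8 bond is cut (aldol condensation) into a 4-silyloxy-4-octadienylcyclopent-2-enone and the (4R,5Z)-4-acetoxy enal of the ester chain. The ring bonds C9–C10 and C11–C12 are then cut together, leaving acetylene and an open-chain 3-oxo thioester.
- Enabling feature: in the five-membered ring, C9 (carbonyl) and C12 (carbinol) are two carbonyl-level carbons held 1,3 by C8, and C10=C11 is an unsubstituted cis CH=CH. The ring is therefore a 3-oxoacyl unit plus acetylene, joined by a nickel-catalysed reductive [3+2] annulation.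
- Forward: dienol → acid → acyl Meldrum's acid → 2-pyridyl 3-oxo thioester; the annulation builds the only ring. The ester chain is made separately (acyl Sonogashira, transfer hydrogenation, acetylation, semihydrogenation, acetal hydrolysis) and joined by aldol addition and elimination; silyl-to-acetate exchange ends the route.
- Stereochemistry: C12 from the chiral P,N ligand on nickel in the annulation, trapped at once as the silyl ether. C4 from Ru-catalysed asymmetric transfer hydrogenation of an ynone. 14Z/17Z come from the starting dienol, 5Z from Lindlar reduction, 7E from thermodynamically controlled elimination.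

Key step: step 4

Remark: target atoms are referred to by prostanoid numbering (C1 ester carbon, C9 ring carbonyl, C12 ring carbinol, C20 chain end).
Assumption: (3Z,6Z)-nona-3,6-dien-1-ol is bought as the flavour-grade chemical.
Assumption: the enantiomer of t-Bu-PHOX that leads to (R)-9 in step 4 can be assigned by a test reaction.

**Step 1**
Reactants: 1 (3Z,6Z)-nona-3,6-dien-1-ol
Product: 2 (3Z,6Z)-nona-3,6-dienoic acid
Conditions: TEMPO (10 mol %), PhI(OAc)2 (2.2 equiv), MeCN/H2O (1:1), 0 → 20 °C
Reagents that add atoms: water, O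
Why: Oxoammonium (TEMPO) oxidation takes the primary alcohol through the aldehyde hydrate to the acid under near-neutral conditions that should leave the skipped (Z,Z)-diene unconjugated; no stereocentre is formed.

**Step 2**
Reactants: 2 (3Z,6Z)-nona-3,6-dienoic acid; 3 Meldrum's acid (2,2-dimethyl-1,3-dioxane-4,6-dione)
Product: 4 5-[(3Z,6Z)-1-hydroxynona-3,6-dien-1-ylidene]-2,2-dimethyl-1,3-dioxane-4,6-dione
Conditions: DCC (1.1 equiv), DMAP (1.5 equiv), CH2Cl2, 0 → 20 °C
Reagents that add atoms: none
Why: Carbodiimide-mediated C-acylation of Meldrum's acid is a standard mild route from an acid to a 3-oxoacyl equivalent and is expected to tolerate the β,γ-unsaturated acid without double-bond migration.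

**Step 3**
Reactants: 4 acyl Meldrum's acid; 5 pyridine-2-thiol
Product: 7 S-(pyridin-2-yl) (5Z,8Z)-3-oxoundeca-5,8-dienethioate, via acylketene 6 (not isolated)
Conditions: toluene, 80 °C
Reagents that add atoms: none
Why: Thermal cycloreversion of the acyl Meldrum's acid (loss of acetone and CO2) gives the acylketene, which the thiol traps at sulfur; this acylketene thiolysis is the usual route to β-keto thioesters.

**Step 4**
Reactants: 7 S-(pyridin-2-yl) (5Z,8Z)-3-oxoundeca-5,8-dienethioate; 8 acetylene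
Product: 9 (4R)-4-[(2Z,5Z)-octa-2,5-dien-1-yl]-4-[(triethylsilyl)oxy]cyclopent-2-en-1-one
Conditions: NiBr2(MeOCH2CH2OMe) (10 mol %), t-Bu-PHOX (12 mol %, enantiomer giving the R enone), Mn powder (3 equiv), Et3SiCl (2 equiv), C2H2 (1 atm), DMA/THF, 0 → 25 °C, slow addition of 7
Reagents that add atoms: chlorotriethylsilane, CC[Si](Cl)(CC)CC
Why: Proposed new method: zerovalent nickel (from the nickel bromide and Mn) carrying the P,N ligand should undergo oxidative addition into the N-chelated C(acyl)–S bond of 7, syn acylnickelation of acetylene (forming C9–C10) and 1,2-addition of the resulting cis alkenyl–nickel bond to the ketone carbon C12 (forming C11–C12), after which Et3SiCl silylates the nickel alkoxide and Mn returns divalent nickel to the zerovalent state; the closest known reaction type is the nickel- or cobalt-catalysed reductive [3+2] annulation of ortho-haloaryl ketones with alkynes to indenols, here with an acyl–nickel bond in place of an aryl–nickel bond and with acyl–nickel generation as in nickel/Mn reductive ketone syntheses from 2-pyridyl thioesters. The cyclopentenone ring closes in the 5-exo-trig mode by attack of the alkenyl carbon C11 on the C12 carbonyl after the intermolecular C9–C10 bond has formed. The only new stereocentre, C12, is set in this 1,2-addition by the chiral ligand on divalent nickel, as in known enantioselective additions of alkenyl–nickel bonds to ketones, and immediate O-silylation should block retro-aldol racemisation of the tertiary alkoxide. The step needs chemoselective C–S activation, a single acetylene insertion and ring closure faster than protonolysis by the acidic C8 methylene; the 1,3-placement of thioester and ketone (five-membered transition state reached from the cis geometry of syn insertion), the absence of any other oxidative-addition site in 7, and a low stationary concentration of 7 are expected to secure this.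

**Step 5**
Reactants: 10 methyl 4-chloro-4-oxobutanoate; 11 3,3-diethoxyprop-1-yne
Product: 12 methyl 7,7-diethoxy-4-oxohept-5-ynoate
Conditions: PdCl2(PPh3)2 (2 mol %), CuI (4 mol %), Et3N (1.2 equiv), THF, 20 °C
Reagents that add atoms: none
Why: Acyl Sonogashira coupling of an acid chloride with a terminal alkyne gives the ynone directly, the acetal and the methyl ester being inert.

**Step 6**
Reactants: 12 methyl 7,7-diethoxy-4-oxohept-5-ynoate
Product: 13 methyl (4R)-7,7-diethoxy-4-hydroxyhept-5-ynoate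
Conditions: Ru[(R,R)-TsDPEN](p-cymene) (1 mol %), i-PrOH, 25 °C
Reagents that add atoms: none
Why: Noyori asymmetric transfer hydrogenation of an ynone, in which the alkynyl group takes the place of the aryl group of aryl ketones in the transition state, so the (R,R)-catalyst should deliver hydride to the face that gives the 4R propargylic alcohol.

**Step 7**
Reactants: 13 methyl (4R)-7,7-diethoxy-4-hydroxyhept-5-ynoate
Product: 14 methyl (4R)-4-acetoxy-7,7-diethoxyhept-5-ynoate
Conditions: Ac2O, pyridine, DMAP (5 mol %), CH2Cl2, 0 °C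
Reagents that add atoms: acetic anhydride, CC(=O)OC(C)=O
Why: DMAP-catalysed acetylation of the secondary alcohol, carried out at once so that the γ-hydroxy ester cannot lactonise, leaves the stereocentre untouched.

**Step 8**
Reactants: 14 methyl (4R)-4-acetoxy-7,7-diethoxyhept-5-ynoate
Product: 15 methyl (4R,5Z)-4-acetoxy-7,7-diethoxyhept-5-enoate
Conditions: H2 (1 atm), Pd/CaCO3 poisoned with Pb(OAc)2, quinoline, EtOAc, 20 °C
Reagents that add atoms: none
Why: Lindlar semihydrogenation adds H2 syn to the alkyne and should give the 5Z alkene, quinoline suppressing over-reduction and hydrogenolysis of the propargylic acetate.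

**Step 9**
Reactants: 15 methyl (4R,5Z)-4-acetoxy-7,7-diethoxyhept-5-enoate
Product: 16 methyl (4R,5Z)-4-acetoxy-7-oxohept-5-enoate
Conditions: Amberlyst-15, acetone/H2O (20:1), 0 °C
Reagents that add atoms: water, O
Why: Mild acid-catalysed acetal hydrolysis over a sulfonic acid resin frees the enal at low temperature, conditions chosen to limit Z-to-E isomerisation of the (Z)-4-acetoxy-2-enal.

**Step 10**
Reactants: 9 (4R)-4-[(2Z,5Z)-octa-2,5-dien-1-yl]-4-[(triethylsilyl)oxy]cyclopent-2-en-1-one; 16 methyl (4R,5Z)-4-acetoxy-7-oxohept-5-enoate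
Product: 18 methyl (4R,5Z)-4-acetoxy-7-hydroxy-7-[(5S)-5-[(2Z,5Z)-octa-2,5-dien-1-yl]-2-oxo-5-[(triethylsilyl)oxy]cyclopent-3-en-1-yl]hept-5-enoate (mixture of diastereomers at C7 and C8), via lithium dienolate 17 (not isolated)
Conditions: LiN(i-Pr)2 (1.05 equiv), THF, −78 °C; then 16, −78 °C; AcOH quench
Reagents that add atoms: none
Why: Kinetic deprotonation at C8, the only enolisable position because C12 is quaternary, gives a cross-conjugated dienolate that should add 1,2 to the aldehyde in a directed aldol addition (loss of silanolate would give an antiaromatic cyclopentadienone and is not expected); the uncontrolled stereocentres at C7 and C8 are removed in step 11.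

**Step 11**
Reactants: 18 aldol adduct
Product: 20 methyl (4R,5Z,7E,12S,14Z,17Z)-4-acetoxy-9-oxo-12-[(triethylsilyl)oxy]prosta-5,7,10,14,17-pentaenoate, via mesylate 19 (not isolated)
Conditions: MsCl, Et3N, CH2Cl2, −20 °C; then DBU, −20 → 0 °C
Reagents that add atoms: none
Why: Mesylation of the β-hydroxy ketone and base-induced E1cB elimination should give the exocyclic enone with the 7E geometry (H7 syn to the carbonyl) that is thermodynamically preferred for 2-alkylidenecyclopentenones, the short cold exposure to base being chosen to preserve the 5Z alkene.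

**Step 12**
Reactants: 20 silyl ether
Product: 21 methyl (4R,5Z,7E,12S,14Z,17Z)-4-acetoxy-12-hydroxy-9-oxoprosta-5,7,10,14,17-pentaenoate
Conditions: HF·pyridine, pyridine/THF, 0 °C
Reagents that add atoms: none
Why: Fluoride-mediated cleavage of the tertiary triethylsilyl ether with buffered HF·pyridine should leave the acetate, the methyl ester and the cross-conjugated dienone untouched.

**Step 13**
Reactants: 21 tertiary alcohol
Product: 22 methyl (4R,5Z,7E,12S,14Z,17Z)-4,12-diacetoxy-9-oxoprosta-5,7,10,14,17-pentaenoate (the target)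
Conditions: Ac2O (excess), DMAP, Et3N, CH2Cl2, 20 °C
Reagents that add atoms: acetic anhydride, CC(=O)OC(C)=O
Why: DMAP-catalysed acyl transfer acetylates the tertiary allylic alcohol with retention, since ionisation at C12 would give an antiaromatic hydroxycyclopentadienyl-type cation and is not expected under basic conditions.

**Compound list**

1 | (3Z,6Z)-nona-3,6-dien-1-ol | CC/C=C\C/C=C\CCO | starting material
2 | (3Z,6Z)-nona-3,6-dienoic acid | CC/C=C\C/C=C\CC(=O)O | intermediate
3 | Meldrum's acid (2,2-dimethyl-1,3-dioxane-4,6-dione) | CC1(C)OC(=O)CC(=O)O1 | starting material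
4 | 5-[(3Z,6Z)-1-hydroxynona-3,6-dien-1-ylidene]-2,2-dimethyl-1,3-dioxane-4,6-dione | CC/C=C\C/C=C\CC(O)=C1C(=O)OC(C)(C)OC1=O | intermediate
5 | pyridine-2-thiol | Sc1ccccn1 | starting material
6 | (5Z,8Z)-undeca-1,5,8-triene-1,3-dione (acylketene) | CC/C=C\C/C=C\CC(=O)C=C=O | intermediate (not isolated)
7 | S-(pyridin-2-yl) (5Z,8Z)-3-oxoundeca-5,8-dienethioate | CC/C=C\C/C=C\CC(=O)CC(=O)Sc1ccccn1 | intermediate
8 | acetylene | C#C | starting material
9 | (4R)-4-[(2Z,5Z)-octa-2,5-dien-1-yl]-4-[(triethylsilyl)oxy]cyclopent-2-en-1-one | CC/C=C\C/C=C\C[C@]1(O[Si](CC)(CC)CC)C=CC(=O)C1 | intermediate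
10 | methyl 4-chloro-4-oxobutanoate | COC(=O)CCC(=O)Cl | starting material
11 | 3,3-diethoxyprop-1-yne | CCOC(OCC)C#C | starting material
12 | methyl 7,7-diethoxy-4-oxohept-5-ynoate | CCOC(OCC)C#CC(=O)CCC(=O)OC | intermediate
13 | methyl (4R)-7,7-diethoxy-4-hydroxyhept-5-ynoate | CCOC(OCC)C#C[C@@H](CCC(=O)OC)O | intermediate
14 | methyl (4R)-4-acetoxy-7,7-diethoxyhept-5-ynoate | CCOC(OCC)C#C[C@@H](CCC(=O)OC)OC(C)=O | intermediate
15 | methyl (4R,5Z)-4-acetoxy-7,7-diethoxyhept-5-enoate | CCOC(OCC)/C=C\[C@@H](CCC(=O)OC)OC(C)=O | intermediate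
16 | methyl (4R,5Z)-4-acetoxy-7-oxohept-5-enoate | O=C/C=C\[C@@H](CCC(=O)OC)OC(C)=O | intermediate
17 | lithium (3S)-3-[(2Z,5Z)-octa-2,5-dien-1-yl]-3-[(triethylsilyl)oxy]cyclopenta-1,4-dien-1-olate (lithium dienolate of 9) | CC/C=C\C/C=C\C[C@]1(O[Si](CC)(CC)CC)C=CC(O[Li])=C1 | intermediate (not isolated)
18 | methyl (4R,5Z)-4-acetoxy-7-hydroxy-7-[(5S)-5-[(2Z,5Z)-octa-2,5-dien-1-yl]-2-oxo-5-[(triethylsilyl)oxy]cyclopent-3-en-1-yl]hept-5-enoate (C7/C8 diastereomer mixture) | CC/C=C\C/C=C\C[C@]1(O[Si](CC)(CC)CC)C=CC(=O)C1C(O)/C=C\[C@@H](CCC(=O)OC)OC(C)=O | intermediate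
19 | 7-methanesulfonate of 18 | CC/C=C\C/C=C\C[C@]1(O[Si](CC)(CC)CC)C=CC(=O)C1C(OS(C)(=O)=O)/C=C\[C@@H](CCC(=O)OC)OC(C)=O | intermediate (not isolated)
20 | methyl (4R,5Z,7E,12S,14Z,17Z)-4-acetoxy-9-oxo-12-[(triethylsilyl)oxy]prosta-5,7,10,14,17-pentaenoate | CC/C=C\C/C=C\C[C@]1(O[Si](CC)(CC)CC)C=CC(=O)/C1=C/C=C\[C@@H](CCC(=O)OC)OC(C)=O | intermediate
21 | methyl (4R,5Z,7E,12S,14Z,17Z)-4-acetoxy-12-hydroxy-9-oxoprosta-5,7,10,14,17-pentaenoate | CC/C=C\C/C=C\C[C@]1(O)C=CC(=O)/C1=C/C=C\[C@@H](CCC(=O)OC)OC(C)=O | intermediate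
22 | methyl (4R,5Z,7E,12S,14Z,17Z)-4,12-diacetoxy-9-oxoprosta-5,7,10,14,17-pentaenoate | CC/C=C\C/C=C\C[C@]1(OC(C)=O)C=CC(=O)/C1=C/C=C\[C@@H](CCC(=O)OC)OC(C)=O | target

**Totals**

Total step count: 13.
Longest linear sequence: 9 steps (steps 5 to 13, from methyl 4-chloro-4-oxobutanoate); the ring branch (steps 1 to 4) joins at step 10.

**Steps most likely to fail**

1. Step 4 (proposed new method). What may go wrong:
- oligomerisation or cyclotrimerisation of acetylene at nickel;
- loss of CO from the acyl–nickel bond before insertion;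
- protonolysis of the alkenyl–nickel bond by the acidic C8 methylene before ring closure;
- reductive self-coupling of the thioester;
- weak enantiofacial discrimination at the ketone.

Fallback (known reactions only; sets out from acid 2, returns at 9). Acid 2 is converted with CDI and MeNH(OMe)·HCl into the Weinreb amide (3Z,6Z)-N-methoxy-N-methylnona-3,6-dienamide F1. Vinylmagnesium bromide gives the vinyl ketone (5Z,8Z)-undeca-1,5,8-trien-3-one F2. A Reformatsky reaction with the zinc reagent from 2-bromo-N-methoxy-N-methylacetamide (Zn dust, THF) adds 1,2 and gives the racemic carbinol (5Z,8Z)-3-ethenyl-3-hydroxy-N-methoxy-N-methylundeca-5,8-dienamide F3. Et3SiOTf/2,6-lutidine gives its triethylsilyl ether (5Z,8Z)-3-ethenyl-N-methoxy-N-methyl-3-[(triethylsilyl)oxy]undeca-5,8-dienamide F4. A second addition of vinylmagnesium bromide gives the dienone (7Z,10Z)-5-ethenyl-5-[(triethylsilyl)oxy]trideca-1,7,10-trien-3-one F5. Ring-closing metathesis with RuCl2(H2IMes)(PCy3)(=CHPh), the second-generation Grubbs catalyst, closes C10=C11 and gives racemic 4-[(2Z,5Z)-octa-2,5-dien-1-yl]-4-[(triethylsilyl)oxy]cyclopent-2-en-1-one F6. Preparative HPLC on a chiral stationary phase then delivers the (R)-enantiomer, compound 9.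

2. Step 11. What may go wrong:
- isomerisation of the 5Z alkene during the base-induced elimination;
- vinylogous loss of the allylic C4 acetate through the extended enolate;
- formation of 7E/7Z mixtures.

Fallback (sets out from 14 and dienolate 17, returns at 20). The alkyne stands in for the 5Z alkene until the exocyclic alkene is in place. Acetal hydrolysis of 14 (Amberlyst-15, wet acetone) gives the ynal methyl (4R)-4-acetoxy-7-oxohept-5-ynoate F7. Aldol addition of 17 gives methyl (4R)-4-acetoxy-7-hydroxy-7-[(5S)-5-[(2Z,5Z)-octa-2,5-dien-1-yl]-2-oxo-5-[(triethylsilyl)oxy]cyclopent-3-en-1-yl]hept-5-ynoate F8. MsCl/Et3N gives its 7-methanesulfonate F9, and DBU gives the enynone methyl (4R,7E,12S,14Z,17Z)-4-acetoxy-9-oxo-12-[(triethylsilyl)oxy]prosta-7,10,14,17-tetraen-5-ynoate F10. Semihydrogenation of the conjugated alkyne (H2, Pd/CaCO3 poisoned with Pb(OAc)2, quinoline) sets the 5Z alkene last and returns to 20.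

3. Step 9. What may go wrong:
- Z-to-E isomerisation of the enal under acid through reversible hydration or dienol formation;
- acid-induced loss or migration of the allylic acetate.

Fallback (sets out from acetal 15 and dienolate 17, returns at 20). The free (Z)-enal is never formed. Dienolate 17 is silylated with Me3SiCl to the silyl dienol ether (3S)-3-[(2Z,5Z)-octa-2,5-dien-1-yl]-3-[(triethylsilyl)oxy]-1-[(trimethylsilyl)oxy]cyclopenta-1,4-diene F11. Me3SiOTf-catalysed Mukaiyama-type addition of F11 to acetal 15 at −78 °C gives the β-ethoxy ketone methyl (4R,5Z)-4-acetoxy-7-ethoxy-7-[(5S)-5-[(2Z,5Z)-octa-2,5-dien-1-yl]-2-oxo-5-[(triethylsilyl)oxy]cyclopent-3-en-1-yl]hept-5-enoate F12. DBU-induced elimination of ethanol then gives 20.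

**Further compounds**

F1 | step 4 | (3Z,6Z)-N-methoxy-N-methylnona-3,6-dienamide | CC/C=C\C/C=C\CC(=O)N(C)OC
F2 | step 4 | (5Z,8Z)-undeca-1,5,8-trien-3-one | CC/C=C\C/C=C\CC(=O)C=C
F3 | step 4 | (5Z,8Z)-3-ethenyl-3-hydroxy-N-methoxy-N-methylundeca-5,8-dienamide (racemic) | CC/C=C\C/C=C\CC(O)(C=C)CC(=O)N(C)OC
F4 | step 4 | (5Z,8Z)-3-ethenyl-N-methoxy-N-methyl-3-[(triethylsilyl)oxy]undeca-5,8-dienamide (racemic) | CC/C=C\C/C=C\CC(O[Si](CC)(CC)CC)(C=C)CC(=O)N(C)OC
F5 | step 4 | (7Z,10Z)-5-ethenyl-5-[(triethylsilyl)oxy]trideca-1,7,10-trien-3-one (racemic) | CC/C=C\C/C=C\CC(O[Si](CC)(CC)CC)(C=C)CC(=O)C=C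
F6 | step 4 | 4-[(2Z,5Z)-octa-2,5-dien-1-yl]-4-[(triethylsilyl)oxy]cyclopent-2-en-1-one (racemic) | CC/C=C\C/C=C\CC1(O[Si](CC)(CC)CC)C=CC(=O)C1
F7 | step 11 | methyl (4R)-4-acetoxy-7-oxohept-5-ynoate | O=CC#C[C@@H](CCC(=O)OC)OC(C)=O
F8 | step 11 | methyl (4R)-4-acetoxy-7-hydroxy-7-[(5S)-5-[(2Z,5Z)-octa-2,5-dien-1-yl]-2-oxo-5-[(triethylsilyl)oxy]cyclopent-3-en-1-yl]hept-5-ynoate | CC/C=C\C/C=C\C[C@]1(O[Si](CC)(CC)CC)C=CC(=O)C1C(O)C#C[C@@H](CCC(=O)OC)OC(C)=O
F9 | step 11 | 7-methanesulfonate of F8 | CC/C=C\C/C=C\C[C@]1(O[Si](CC)(CC)CC)C=CC(=O)C1C(OS(C)(=O)=O)C#C[C@@H](CCC(=O)OC)OC(C)=O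
F10 | step 11 | methyl (4R,7E,12S,14Z,17Z)-4-acetoxy-9-oxo-12-[(triethylsilyl)oxy]prosta-7,10,14,17-tetraen-5-ynoate | CC/C=C\C/C=C\C[C@]1(O[Si](CC)(CC)CC)C=CC(=O)/C1=C/C#C[C@@H](CCC(=O)OC)OC(C)=O
F11 | step 9 | (3S)-3-[(2Z,5Z)-octa-2,5-dien-1-yl]-3-[(triethylsilyl)oxy]-1-[(trimethylsilyl)oxy]cyclopenta-1,4-diene | CC/C=C\C/C=C\C[C@]1(O[Si](CC)(CC)CC)C=CC(O[Si](C)(C)C)=C1
F12 | step 9 | methyl (4R,5Z)-4-acetoxy-7-ethoxy-7-[(5S)-5-[(2Z,5Z)-octa-2,5-dien-1-yl]-2-oxo-5-[(triethylsilyl)oxy]cyclopent-3-en-1-yl]hept-5-enoate | CC/C=C\C/C=C\C[C@]1(O[Si](CC)(CC)CC)C=CC(=O)C1C(OCC)/C=C\[C@@H](CCC(=O)OC)OC(C)=O
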